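**Retrosynthetic overview**
- Cut N1–C2 and C3–C3a together: 3,5-dibromoaniline plus bis(methylthio)acetylene, a two-carbon unit that already carries both SMe groups at the final oxidation level.
- Key C–C bond (C3–C3a): the N-chloroaniline S-aminates the alkynyl sulfide. In the resulting azasulfonium the alkyne carbon, normally a nucleophile (thioester-enolate equivalent), acts as an α-cation (enolonium-type) equivalent and is delivered to the nucleophilic ortho carbon by a [3,3] shift.
- The pyrrole ring is the only ring formed; it closes in the same flask by N-attack on the ketene thionium. The benzene ring is bought, and the symmetry of the aniline fixes the 4,6-dibromo pattern.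
- Bis(methylthio)acetylene comes from trichloroethene (via dilithium acetylide) and MeSSO2Me.

Assumption: the target is achiral (no stereocentre), so there is no enantiomer to select and no stereocontrol step is needed.

**Step 1**
Reactants: 1 trichloroethene
Product: 6 1,2-bis(methylsulfanyl)ethyne, via dichloroethyne 2 (not isolated), via lithium chloroacetylide 3 (not isolated), via dilithium acetylide 4 (not isolated), via lithium (methylsulfanyl)acetylide 5 (not isolated)
Conditions: n-BuLi (3.0 equiv), Et2O, −78 °C → rt; then MeSSO2Me (2.1 equiv), THF, −78 °C → rt; distil
Reagents that add atoms: S-methyl methanethiosulfonate, CS(=O)(=O)SC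
Why: n-BuLi dehydrochlorinates trichloroethene to dichloroethyne and two Cl/Li exchanges give dilithium acetylide (a standard in-situ preparation), whose two carbanions are then sulfenylated one after the other by the thiosulfonate (acetylide sulfenylation; the sulfinate leaving group is non-nucleophilic and does not add to the product).

**Step 2**
Reactants: 7 3,5-dibromoaniline; 6 1,2-bis(methylsulfanyl)ethyne
Product: 12 4,6-dibromo-2,3-bis(methylsulfanyl)-1H-indole, via N-chloro-3,5-dibromoaniline 8 (not isolated), via azasulfonium chloride 9 (not isolated), via dienimine thionium chloride 10 (not isolated), via aminoaryl ketene thionium chloride 11 (not isolated)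
Conditions: t-BuOCl (1.0 equiv), CH2Cl2, −70 °C, 20 min; then 6 (1.1 equiv), −70 → 0 °C; then Et3N (1.2 equiv), 0 °C → rt
Reagents that add atoms: none
Why: Proposed new method: t-BuOCl N-chlorinates the electron-poor aniline and a sulfide sulfur of 6 displaces chloride from nitrogen as in the Gassman indole synthesis (the closest known reaction type, together with the interrupted-Pummerer/[3,3] annulation of phenols with alkynyl or ketene-dithioacetal sulfoxides to 2-sulfanylbenzofurans); in azasulfonium 9 the weak N–S+ bond drives a charge-accelerated [3,3] shift that bonds the SMe-bearing alkyne carbon, normally nucleophilic, to the equally nucleophilic ortho carbon (the sulfonium serves as an enolonium-type α-cation equivalent of a (methylthio)thioacetate), re-aromatisation of 10 gives ketene thionium 11, its central carbon is captured 5-endo by the adjacent NH2, and loss of HCl to Et3N gives the indole with both SMe groups in place; the weak base does not form the unstabilised S-methyl ylide, the two ortho positions of 7 are equivalent so only the 4,6-dibromo isomer can form, and no stereocentre is created.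

**Compound list**
1 | trichloroethene | ClC=C(Cl)Cl | starting material
2 | dichloroethyne | ClC#CCl | intermediate
3 | lithium chloroacetylide | [Li]C#CCl | intermediate
4 | dilithium acetylide | [Li]C#C[Li] | intermediate
5 | lithium (methylsulfanyl)acetylide | [Li]C#CSC | intermediate
6 | 1,2-bis(methylsulfanyl)ethyne (bis(methylthio)acetylene) | CSC#CSC | intermediate
7 | 3,5-dibromoaniline | Nc1cc(Br)cc(Br)c1 | starting material
8 | N-chloro-3,5-dibromoaniline | ClNc1cc(Br)cc(Br)c1 | intermediate
9 | azasulfonium chloride: (3,5-dibromoanilino)(methyl)[(methylsulfanyl)ethynyl]sulfonium chloride (racemic at S) | C[S+](Nc1cc(Br)cc(Br)c1)C#CSC.[Cl-] | intermediate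
10 | dienimine thionium chloride: [2-(2,4-dibromo-6-iminocyclohexa-2,4-dien-1-yl)-2-(methylsulfanyl)ethenylidene](methyl)sulfonium chloride (racemic, transient sp3 centre) | C[S+]=C=C(SC)C1C(=N)C=C(Br)C=C1Br.[Cl-] | intermediate
11 | aminoaryl ketene thionium chloride: [2-(2-amino-4,6-dibromophenyl)-2-(methylsulfanyl)ethenylidene](methyl)sulfonium chloride | C[S+]=C=C(SC)c1c(N)cc(Br)cc1Br.[Cl-] | intermediate
12 | 4,6-dibromo-2,3-bis(methylsulfanyl)-1H-indole | CSc1[nH]c2cc(Br)cc(Br)c2c1SC | target

**Step count and risks**
Total steps: 2. Longest linear sequence: 2 (1 → 6 → 12; 7 enters in step 2).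

The route has only two steps, so both are ranked. Step 2 holds two independent risk events and is entered twice.

Risk 1, step 2, formation of the N–S bond. The N-chloroaniline may chlorinate the electron-rich alkyne at carbon instead of being attacked at nitrogen by sulfur. The fallback inverts the polarity of the N–S bond formation and sets out from 6. One equivalent of mCPBA (CH2Cl2, −78 °C) gives 1-(methylsulfinyl)-2-(methylsulfanyl)ethyne F1; the second sulfur is deactivated once the first is oxidised. Oxalyl chloride at −78 °C converts it into chloro(methyl)[(methylsulfanyl)ethynyl]sulfonium chloride F2. The free aniline 7 then attacks the electrophilic sulfur (interrupted Pummerer mode) and the sequence comes back to the route at 9, which is warmed and treated with Et3N as in step 2.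

Risk 2, step 2, the [3,3] shift and ring closure. Chloride or amine may add to the alkynylsulfonium in conjugate fashion, or the shift to the bromine-flanked ortho carbon may be slow. The fallback keeps the sulfonium-based ortho C–C bond formation but uses the proven sp3 ylide variant and sets out from 8. (Methylsulfanyl)acetaldehyde dimethyl acetal at −70 °C gives (3,5-dibromoanilino)(2,2-dimethoxyethyl)(methyl)sulfonium chloride F3. Et3N triggers the Sommelet–Hauser [2,3] shift to 3,5-dibromo-2-[2,2-dimethoxy-1-(methylsulfanyl)ethyl]aniline F4. HCl in Et2O closes and aromatises this to 4,6-dibromo-3-(methylsulfanyl)-1H-indole F5. Electrophilic sulfenylation at C2 with N-(methylsulfanyl)phthalimide and TFA in CH2Cl2 then comes back to the route at 12.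

Risk 3, step 1, double sulfenylation of the insoluble dilithium acetylide. This may stop at mixtures or give low mass recovery. The fallback builds the two C–S bonds by different logic and sets out from 1. NaSMe in THF/DMF adds to dichloroethyne 2 generated in situ and gives (E)-1,2-dichloro-1-(methylsulfanyl)ethene F6. Two equivalents of n-BuLi (THF, −78 °C) eliminate HCl to give 1-chloro-2-(methylsulfanyl)ethyne F7 and exchange its chlorine for lithium. This comes back to the route at the soluble mono-acetylide 5, which is sulfenylated with MeSSO2Me to 6 as in step 1.

**Further compounds**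
F1 | step 2 | 1-(methylsulfinyl)-2-(methylsulfanyl)ethyne (racemic at S) | CS(=O)C#CSC
F2 | step 2 | chloro(methyl)[(methylsulfanyl)ethynyl]sulfonium chloride | C[S+](Cl)C#CSC.[Cl-]
F3 | step 2 | (3,5-dibromoanilino)(2,2-dimethoxyethyl)(methyl)sulfonium chloride | C[S+](Nc1cc(Br)cc(Br)c1)CC(OC)OC.[Cl-]
F4 | step 2 | 3,5-dibromo-2-[2,2-dimethoxy-1-(methylsulfanyl)ethyl]aniline (racemic) | COC(OC)C(SC)c1c(N)cc(Br)cc1Br
F5 | step 2 | 4,6-dibromo-3-(methylsulfanyl)-1H-indole | CSc1c[nH]c2cc(Br)cc(Br)c12
F6 | step 1 | (E)-1,2-dichloro-1-(methylsulfanyl)ethene | Cl/C=C(/Cl)SC
F7 | step 1 | 1-chloro-2-(methylsulfanyl)ethyne | ClC#CSC
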